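The quinone ring (ring A, numbered so that C1 is the carbonyl between methoxy-bearing C2 and chain-bearing C6, with C4 the other carbonyl) is cut back to a dihydroresorcinol whose C2 and C4 already carry oxygen. The key step exploits C6: flanked by C5 and C1 and meta to the C2 and C4 oxygens, it is the carbonyl carbon of octadecanal, while C5–C4 come from dimethyl malonate and C1–C2–C3 from methyl acetoacetate. One pot forms C5–C6, C6–C1 and C3–C4 and closes ring A from three commercial, unprotected components. Saponification with decarboxylation, aromatising O-methylation and para-oxidation at C1 finish the synthesis.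

Key step: step 1

Remark: octadecanal is assumed to be used freshly distilled; compounds 5–9 are drawn as keto tautomers (6–8 should be largely enolised), and their sp3 centres form as mixtures that are all removed before the achiral target.

Step 1
Reactants: 1 octadecanal; 2 dimethyl malonate; 3 methyl acetoacetate
Product: 6 dimethyl 2-heptadecyl-4,6-dioxocyclohexane-1,3-dicarboxylate, via alkylidene malonate 4 (not isolated), via Michael adduct 5 (not isolated)
Conditions: 1, 2 (1.05 equiv), piperidine (10 mol %), AcOH (10 mol %), toluene, Dean–Stark, reflux; then 3 (1.0 equiv), NaOMe (2 equiv), MeOH, rt to reflux; aq. HCl, 0 °C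
Reagents that add atoms: none
Why: Piperidinium acetate condenses 1 with 2 in an iminium-mediated Knoevenagel reaction to 4 before any strong base or the more reactive acetoacetate is present, which keeps aldehyde self-aldolisation and acetoacetate homo-adducts out of the first stage. Methoxide then adds the C2 enolate of 3 to 4 in a Michael reaction (C6–C1) to give 5, and the small equilibrium share of the terminal methyl-ketone enolate of 5 attacks one malonate ester carbonyl in a Claisen (Dieckmann-type) condensation (C3–C4) with loss of methoxide. This ring closure is 6-exo-trig, every other carbon–carbon pairing of enolate and carbonyl in 5 would give a four-membered ring, and the closure is pulled forward by formation of the stabilised enolate of the cyclic tricarbonyl product, hence more than one equivalent of NaOMe. The closest known chemistry is the Vorländer dihydroresorcinol synthesis (Michael addition then Claisen closure between a malonate and a methyl ketone partner), here run on an alkylidene malonate with an acetoacetate and telescoped with the Knoevenagel stage. The three ring sp3 centres arise without control, which is immaterial because all are enolisable and are erased by decarboxylation and aromatisation. The selectivity needed is cross- over homo-condensation, secured by the staged addition, the 1:1:1 stoichiometry and the fact that either order of Michael addition leads to the same adduct 5.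

Step 2
Reactants: 6 dimethyl 2-heptadecyl-4,6-dioxocyclohexane-1,3-dicarboxylate
Product: 8 5-heptadecylcyclohexane-1,3-dione, via dicarboxylic acid 7 (not isolated)
Conditions: NaOH (aq., 5 equiv), MeOH, reflux; then HCl to pH 1, 90 °C
Reagents that add atoms: none
Why: Saponification of both β-keto esters and acid-induced loss of CO2 from the resulting β-keto acids is the standard finish of dihydroresorcinol (dimedone-type) syntheses, and the cyclic 1,3-dione is stable as its enolate in base and as its enol in acid.

Step 3
Reactants: 8 5-heptadecylcyclohexane-1,3-dione
Product: 10 3-heptadecyl-5-methoxyphenol, via enol ether 9 (not isolated)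
Conditions: I2 (2 equiv), MeOH, reflux; aq. Na2S2O3 work-up
Reagents that add atoms: methanol, CO
Why: Iodine–methanol aromatisation of a cyclohexane-1,3-dione, in which HI formed in situ catalyses enol etherification to 9, α-iodination and loss of HI give the dienone tautomer of the phenol, and the phenolic OH of 10 is not etherified further by methanol, so the monomethyl ether should predominate.

Step 4
Reactants: 10 3-heptadecyl-5-methoxyphenol
Product: 11 2-heptadecyl-6-methoxycyclohexa-2,5-diene-1,4-dione (2-heptadecyl-6-methoxy-1,4-benzoquinone)
Conditions: (KSO3)2NO (2.5 equiv), Na2HPO4/KH2PO4 buffer (pH 7), methyltrioctylammonium chloride (cat.), CH2Cl2/H2O, rt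
Reagents that add atoms: potassium nitrosodisulfonate (KSO3)2NO, [K+].[K+].[O]N(S(=O)(=O)[O-])S(=O)(=O)[O-]
Why: Teuber oxidation, in which the phenoxyl radical formed by one equivalent of (KSO3)2NO is trapped by a second at the free para carbon C1 (the only para position, between the methoxy and heptadecyl groups) and the adduct collapses to the para-quinone, the phase-transfer catalyst bringing the anionic radical to the lipophilic phenol.

Compound list
1 | octadecanal | CCCCCCCCCCCCCCCCCC=O | starting material
2 | dimethyl malonate | COC(=O)CC(=O)OC | starting material
3 | methyl acetoacetate | CC(=O)CC(=O)OC | starting material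
4 | dimethyl 2-octadecylidenepropanedioate (alkylidene malonate) | CCCCCCCCCCCCCCCCCC=C(C(=O)OC)C(=O)OC | intermediate
5 | trimethyl 2-heptadecyl-4-oxopentane-1,1,3-tricarboxylate (Michael adduct, mixture of diastereomers) | CCCCCCCCCCCCCCCCCC(C(C(=O)OC)C(=O)OC)C(C(C)=O)C(=O)OC | intermediate
6 | dimethyl 2-heptadecyl-4,6-dioxocyclohexane-1,3-dicarboxylate (mixture of stereoisomers and enol tautomers) | CCCCCCCCCCCCCCCCCC1C(C(=O)OC)C(=O)CC(=O)C1C(=O)OC | intermediate
7 | 2-heptadecyl-4,6-dioxocyclohexane-1,3-dicarboxylic acid (mixture of stereoisomers) | CCCCCCCCCCCCCCCCCC1C(C(=O)O)C(=O)CC(=O)C1C(=O)O | intermediate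
8 | 5-heptadecylcyclohexane-1,3-dione | CCCCCCCCCCCCCCCCCC1CC(=O)CC(=O)C1 | intermediate
9 | 5-heptadecyl-3-methoxycyclohex-2-en-1-one (racemic) | CCCCCCCCCCCCCCCCCC1CC(=O)C=C(OC)C1 | intermediate
10 | 3-heptadecyl-5-methoxyphenol | CCCCCCCCCCCCCCCCCc1cc(O)cc(OC)c1 | intermediate
11 | 2-heptadecyl-6-methoxycyclohexa-2,5-diene-1,4-dione | CCCCCCCCCCCCCCCCCC1=CC(=O)C=C(OC)C1=O | target

Total step count: 4. Longest linear sequence: 4 steps (from 1).

Steps most likely to fail

Step 1. The Claisen closure may be slow because adduct 5 rests as its doubly stabilised enolate. That would leave time for retro-Michael scrambling to homo-adducts and for aldol-type cyclisation, on top of any aldehyde self-condensation during the Knoevenagel stage. The fallback sets out from 1 and returns at 8, using the two-component Vorländer sequence. Wittig olefination of 1 with Ph3P=CHC(O)CH3 (toluene, 80 °C) should give (E)-henicos-3-en-2-one F1. With 2 and NaOMe in refluxing MeOH, F1 should undergo Michael addition to dimethyl 2-(2-oxohenicosan-4-yl)malonate F2 (not isolated) and Claisen closure to methyl 2-heptadecyl-4,6-dioxocyclohexane-1-carboxylate F3. Aqueous NaOH at reflux, then HCl and heat, should pass through 2-heptadecyl-4,6-dioxocyclohexane-1-carboxylic acid F4 (not isolated) to the dione 8.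

Step 3. Ketalisation of the enol ether before dehydrogenation would lead to over-methylation (the dimethyl ether), and dehydrogenation may be incomplete or accompanied by ring iodination. The fallback sets out from 8 and returns at 10, separating etherification from dehydrogenation. TsOH (cat.) in refluxing MeOH should give 9, here isolated. Kinetic deprotonation of 9 at the α' carbon with LiN(iPr)2 (THF, −78 °C) and trapping with PhSeCl should give 5-heptadecyl-3-methoxy-6-(phenylselanyl)cyclohex-2-en-1-one F5. H2O2 (CH2Cl2, pyridine, 0 °C to rt) should oxidise F5 to 5-heptadecyl-3-methoxy-6-(phenylseleninyl)cyclohex-2-en-1-one F6 (not isolated), whose syn-elimination and tautomerisation give 10.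

Step 4. Phase contact between the lipophilic phenol and the aqueous radical salt may be poor, ortho-oxidation or oxidative coupling may compete, and the reagent may decompose. The fallback sets out from 10 and returns at 11, installing the para heteroatom by electrophilic substitution. Nitrosation with NaNO2 in AcOH/EtOH at 0 °C should give 3-heptadecyl-5-methoxy-4-nitrosophenol F7, para-selectivity following the behaviour of 3,5-disubstituted phenols. Reduction with Na2S2O4 (aq. EtOH/THF) should give 4-amino-3-heptadecyl-5-methoxyphenol F8. Oxidation with FeCl3 in aq. HCl/EtOAc should give 3-heptadecyl-4-imino-5-methoxycyclohexa-2,5-dien-1-one F9 (not isolated), which hydrolyses in the acidic medium to 11.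

Further compounds
F1 | step 1 | (E)-henicos-3-en-2-one | CCCCCCCCCCCCCCCCC/C=C/C(C)=O
F2 | step 1 | dimethyl 2-(2-oxohenicosan-4-yl)malonate (racemic) | CCCCCCCCCCCCCCCCCC(CC(C)=O)C(C(=O)OC)C(=O)OC
F3 | step 1 | methyl 2-heptadecyl-4,6-dioxocyclohexane-1-carboxylate (mixture of stereoisomers) | CCCCCCCCCCCCCCCCCC1CC(=O)CC(=O)C1C(=O)OC
F4 | step 1 | 2-heptadecyl-4,6-dioxocyclohexane-1-carboxylic acid (mixture of stereoisomers) | CCCCCCCCCCCCCCCCCC1CC(=O)CC(=O)C1C(=O)O
F5 | step 3 | 5-heptadecyl-3-methoxy-6-(phenylselanyl)cyclohex-2-en-1-one (racemic, relative configuration not controlled) | CCCCCCCCCCCCCCCCCC1CC(OC)=CC(=O)C1[Se]c2ccccc2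
F6 | step 3 | 5-heptadecyl-3-methoxy-6-(phenylseleninyl)cyclohex-2-en-1-one (mixture of stereoisomers) | CCCCCCCCCCCCCCCCCC1CC(OC)=CC(=O)C1[Se](=O)c2ccccc2
F7 | step 4 | 3-heptadecyl-5-methoxy-4-nitrosophenol | CCCCCCCCCCCCCCCCCc1cc(O)cc(OC)c1N=O
F8 | step 4 | 4-amino-3-heptadecyl-5-methoxyphenol | CCCCCCCCCCCCCCCCCc1cc(O)cc(OC)c1N
F9 | step 4 | 3-heptadecyl-4-imino-5-methoxycyclohexa-2,5-dien-1-one | CCCCCCCCCCCCCCCCCC1=CC(=O)C=C(OC)C1=N
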